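The target is the ring-opened form of a cis-fused dihydropyran: the enol oxygen and C2 of the cyclohexane-1,3-dione ring, the bridging CH2, C2′ and the carbinol carbon C1′ of the cyclopentene outline a six-membered ring, and OH and CH2 are cis on C1′/C2′. (S)-4-Methoxycyclohexane-1,3-dione, formaldehyde and a silyl-protected (S)-3-methylcyclopent-2-enol are therefore united in a domino Knoevenagel/hetero-Diels–Alder reaction, which forms the CH2–C2′ and O–C1′ bonds suprafacially and sets both ring stereocentres. The pyran then masks dione and tertiary alcohol while the C3′ oxygen is converted, via an enol triflate, into the (Z)-dienyl side chain; hydroxide finally opens the pyran.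

Key step: step 10

Locants used below: dione ring C1–C6 (C2 carries the CH2, C4 the OMe); cyclopentene C1′ (C(CH3)–O), C2′ (CH carrying the CH2), C3′ (side-chain carbon), C4′ (=CH), C5′ (CH2).

Remark (assumption): in step 10 the pyran is drawn as closed through the dione oxygen remote from the methoxy group. Closure through the other oxygen would give a constitutional isomer that passes through steps 11–15 in the same way and ends at the same compound 24.

Step 1
Reactants: 1 1,4-dioxaspiro[4.5]decan-7-one
Product: 2 (8S)-8-[(phenylamino)oxy]-1,4-dioxaspiro[4.5]decan-7-one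
Conditions: PhNO (slow addition), D-proline (20 mol %), DMF, 0 °C, ketone in excess
Reagents that add atoms: nitrosobenzene, O=Nc1ccccc1
Why: Proline-catalysed α-aminoxylation (enamine catalysis): the enamine should form at C8, away from the quaternary ketal carbon, and the carboxylic acid of D-proline steers O-attack on nitrosobenzene to one face, which should set C8 as (S).

Step 2
Reactants: 2 (8S)-8-[(phenylamino)oxy]-1,4-dioxaspiro[4.5]decan-7-one
Product: 3 (8S)-8-hydroxy-1,4-dioxaspiro[4.5]decan-7-one
Conditions: H2 (1 atm), 10% Pd/C, EtOAc, rt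
Reagents that add atoms: none
Why: N–O hydrogenolysis cleaves the weak N–O bond under neutral conditions that should leave ketone, ketal and the α-stereocentre untouched.

Step 3
Reactants: 3 (8S)-8-hydroxy-1,4-dioxaspiro[4.5]decan-7-one
Product: 4 (8S)-8-methoxy-1,4-dioxaspiro[4.5]decan-7-one
Conditions: MeI (excess), Ag2O, 4 Å MS, MeCN, rt, dark
Reagents that add atoms: iodomethane, CI
Why: Purdie methylation etherifies the α-hydroxy ketone under near-neutral conditions, so the α-stereocentre should not enolise.

Step 4
Reactants: 4 (8S)-8-methoxy-1,4-dioxaspiro[4.5]decan-7-one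
Product: 5 (4S)-4-methoxycyclohexane-1,3-dione
Conditions: 1 M aq. HCl, THF, 0 °C to rt
Reagents that add atoms: water, O
Why: Acid-catalysed ketal hydrolysis unmasks the 1,3-dione, which enolises between the two carbonyls (C2) and not toward C4, so the methoxy stereocentre should be retained.

Step 5
Reactants: 6 3-methylcyclopent-2-en-1-one
Product: 7 (1S)-3-methylcyclopent-2-en-1-ol
Conditions: (R)-2-methyl-CBS-oxazaborolidine (10 mol %), BH3·SMe2, THF, −20 °C; MeOH quench, aqueous work-up
Reagents that add atoms: none
Why: Corey–Bakshi–Shibata reduction: the (R)-oxazaborolidine binds the ketone with the alkenyl arm as the large group and should deliver hydride 1,2 to give the (S)-allylic alcohol.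

Step 6
Reactants: 7 (1S)-3-methylcyclopent-2-en-1-ol
Product: 8 tert-butyldimethyl{[(1S)-3-methylcyclopent-2-en-1-yl]oxy}silane
Conditions: TBSCl, imidazole, DMF, rt
Reagents that add atoms: tert-butyldimethylsilyl chloride, CC(C)(C)[Si](C)(C)Cl
Why: Standard silylation of a secondary alcohol; the bulky silyl ether later shields one face of the neighbouring alkene.

Step 7
Reactants: 9 but-2-yn-1-ol
Product: 11 (2Z)-3-iodobut-2-en-1-ol, via cyclic alkenylalanate 10 (not isolated)
Conditions: Red-Al, THF, 0 °C to rt; EtOAc; then I2, THF, −78 to 0 °C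
Reagents that add atoms: iodine, II
Why: Alkoxide-directed trans-hydroalumination of the propargylic alcohol gives the five-membered alkenylalanate, and iodinolysis with retention should fix the Z geometry (I cis to CH2OH).

Step 8
Reactants: 11 (2Z)-3-iodobut-2-en-1-ol
Product: 12 (2Z)-1-bromo-3-iodobut-2-ene
Conditions: CBr4, PPh3, CH2Cl2, 0 °C; used directly
Reagents that add atoms: tetrabromomethane, BrC(Br)(Br)Br
Why: Appel reaction: SN2 displacement at the primary allylic carbon should leave the alkenyl iodide and the alkene geometry untouched.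

Step 9
Reactants: 12 (2Z)-1-bromo-3-iodobut-2-ene; 13 (2-methylprop-1-en-1-yl)magnesium bromide
Product: 14 (2Z)-2-iodo-6-methylhepta-2,5-diene
Conditions: CuI (5 mol %), THF, −30 to 0 °C
Reagents that add atoms: none
Why: Copper-catalysed allylic substitution of the primary allylic bromide by the alkenyl Grignard reagent; at low temperature and without palladium the alkenyl iodide should stay intact and no stereocentre or alkene geometry is affected.

Step 10
Reactants: 5 (4S)-4-methoxycyclohexane-1,3-dione; 15 formaldehyde (as paraformaldehyde); 8 tert-butyldimethyl{[(1S)-3-methylcyclopent-2-en-1-yl]oxy}silane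
Product: 17 (1S,3aS,7S,9aR)-1-[(tert-butyldimethylsilyl)oxy]-7-methoxy-3a-methyl-2,3,3a,5,6,7,9,9a-octahydrocyclopenta[b]chromen-8(1H)-one, via methylene dione 16 (not isolated)
Conditions: (CH2O)n (3 equiv), 8 (3 equiv, excess recovered), ethylenediammonium diacetate (10 mol %), MeCN, 80 °C, sealed tube
Reagents that add atoms: none
Why: Amine-catalysed Knoevenagel condensation of 5 with formaldehyde gives the 2-methylene-1,3-dione 16, a 1-oxadiene that reacts with the trisubstituted alkene of 8 in an inverse-electron-demand hetero-Diels–Alder reaction, forming the CH2–C2′ bond and the O–C1′ bond in one operation. The closest known reaction type is the domino Knoevenagel/hetero-Diels–Alder reaction and the [4+2] coupling of methylene-1,3-diones (ortho-quinone-methide analogues) with terpene olefins. The dihydropyran ring is closed in the [4+2] mode, concerted but asynchronous, with carbon–carbon bonding leading at the less substituted C2′ and oxygen closing on the tertiary C1′, which also fixes the regiochemistry. C1′ and C2′ are set cis by suprafacial addition to the ring alkene, and their absolute configuration by approach anti to the OTBS group on the adjacent C3′. The step needs the alkene to outcompete Michael addition of a second molecule of 5 to 16, which the excess of 8 and the slow release of formaldehyde from the polymer should secure; closure is expected through the less hindered, more electron-rich oxygen remote from the methoxy group.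

Step 11
Reactants: 17 (1S,3aS,7S,9aR)-1-[(tert-butyldimethylsilyl)oxy]-7-methoxy-3a-methyl-2,3,3a,5,6,7,9,9a-octahydrocyclopenta[b]chromen-8(1H)-one
Product: 18 (1S,3aS,7S,9aR)-1-hydroxy-7-methoxy-3a-methyl-2,3,3a,5,6,7,9,9a-octahydrocyclopenta[b]chromen-8(1H)-one
Conditions: TBAF, THF, 0 °C to rt
Reagents that add atoms: none
Why: Fluoride-mediated desilylation; the vinylogous ester and the α-methoxy ketone should tolerate TBAF.

Step 12
Reactants: 18 (1S,3aS,7S,9aR)-1-hydroxy-7-methoxy-3a-methyl-2,3,3a,5,6,7,9,9a-octahydrocyclopenta[b]chromen-8(1H)-one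
Product: 19 (3aS,7S,9aS)-7-methoxy-3a-methyl-2,3,3a,5,6,7,9,9a-octahydrocyclopenta[b]chromene-1,8-dione
Conditions: Dess–Martin periodinane, NaHCO3, CH2Cl2, 0 °C to rt; used without chromatography
Reagents that add atoms: none
Why: Dess–Martin oxidation under buffered, non-basic conditions, chosen because the product is a β-alkoxy ketone that base could open by E1cB loss of the pyran oxygen; the temporary C3′ stereocentre is removed here.

Step 13
Reactants: 19 (3aS,7S,9aS)-7-methoxy-3a-methyl-2,3,3a,5,6,7,9,9a-octahydrocyclopenta[b]chromene-1,8-dione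
Product: 20 (3aS,7S,9aS)-7-methoxy-3a-methyl-8-oxo-3,3a,5,6,7,8,9,9a-octahydrocyclopenta[b]chromen-1-yl trifluoromethanesulfonate
Conditions: KHMDS (1.1 equiv), THF, −78 °C (19 added to the base); N-(5-chloropyridin-2-yl)bis(trifluoromethanesulfonyl)imide, −78 °C; aq. NH4Cl
Reagents that add atoms: N-(5-chloropyridin-2-yl)bis(trifluoromethanesulfonyl)imide, FC(F)(F)S(=O)(=O)N(c1ccc(Cl)cn1)S(=O)(=O)C(F)(F)F
Why: Kinetic enolate formation and O-triflation: the bulky amide base should deprotonate the unhindered C4′ methylene rather than the C2′ methine or the less acidic vinylogous ester positions, and the C4′ enolate has no β-leaving group, so the C3′=C4′ enol triflate should form with C2′ intact.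

Step 14
Reactants: 14 (2Z)-2-iodo-6-methylhepta-2,5-diene; 20 (3aS,7S,9aS)-7-methoxy-3a-methyl-8-oxo-3,3a,5,6,7,8,9,9a-octahydrocyclopenta[b]chromen-1-yl trifluoromethanesulfonate
Product: 23 (3aS,7S,9aR)-7-methoxy-3a-methyl-1-[(2Z)-6-methylhepta-2,5-dien-2-yl]-3,3a,5,6,7,9-hexahydrocyclopenta[b]chromen-8(9aH)-one, via alkenyllithium 21 (not isolated), via alkenylzinc bromide 22 (not isolated)
Conditions: 14, t-BuLi (2 equiv), Et2O, −78 °C; ZnBr2, THF, −78 to 0 °C; then 20, Pd(PPh3)4 (5 mol %), THF, rt
Reagents that add atoms: none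
Why: Negishi coupling: iodine–lithium exchange, transmetallation to zinc and the sp2–sp2 coupling with the enol triflate all proceed with retention, so the Z geometry should be carried into the diene, and the organozinc tolerates the ketone and vinylogous ester.

Step 15
Reactants: 23 (3aS,7S,9aR)-7-methoxy-3a-methyl-1-[(2Z)-6-methylhepta-2,5-dien-2-yl]-3,3a,5,6,7,9-hexahydrocyclopenta[b]chromen-8(9aH)-one
Product: 24 (4S)-3-hydroxy-2-{[(1R,2S)-2-hydroxy-2-methyl-5-[(2Z)-6-methylhepta-2,5-dien-2-yl]cyclopent-4-en-1-yl]methyl}-4-methoxycyclohex-2-en-1-one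
Conditions: LiOH·H2O (3 equiv), THF/H2O 3:1, 0 °C to rt; then 0.5 M HCl to pH 6 at 0 °C
Reagents that add atoms: lithium hydroxide (aqueous), [Li+].[OH-]
Why: Vinylogous ester saponification by addition–elimination: hydroxide adds to the enol-ether carbon and the tertiary alkoxide leaves, so the C1′–O bond is never broken (retention at C1′), the stable 1,3-dione enolate is the sink, and acidification only to pH 6 should avoid re-closure.

Compound list
1 | 1,4-dioxaspiro[4.5]decan-7-one | O=C1CC2(CCC1)OCCO2 | starting material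
2 | (8S)-8-[(phenylamino)oxy]-1,4-dioxaspiro[4.5]decan-7-one | O=C1CC2(CC[C@@H]1ONc1ccccc1)OCCO2 | intermediate
3 | (8S)-8-hydroxy-1,4-dioxaspiro[4.5]decan-7-one | O=C1CC2(CC[C@@H]1O)OCCO2 | intermediate
4 | (8S)-8-methoxy-1,4-dioxaspiro[4.5]decan-7-one | O=C1CC2(CC[C@@H]1OC)OCCO2 | intermediate
5 | (4S)-4-methoxycyclohexane-1,3-dione | CO[C@H]1CCC(=O)CC1=O | intermediate
6 | 3-methylcyclopent-2-en-1-one | CC1=CC(=O)CC1 | starting material
7 | (1S)-3-methylcyclopent-2-en-1-ol | CC1=C[C@@H](O)CC1 | intermediate
8 | tert-butyldimethyl{[(1S)-3-methylcyclopent-2-en-1-yl]oxy}silane | CC1=C[C@@H](O[Si](C)(C)C(C)(C)C)CC1 | intermediate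
9 | but-2-yn-1-ol | CC#CCO | starting material
10 | sodium cyclic alkenylalanate from 9 and Red-Al (Al bonded to C3 and to the alkoxide oxygen; formed in situ) | CC1=CCO[Al-]1(OCCOC)OCCOC.[Na+] | intermediate
11 | (2Z)-3-iodobut-2-en-1-ol | C/C(I)=C/CO | intermediate
12 | (2Z)-1-bromo-3-iodobut-2-ene | C/C(I)=C/CBr | intermediate
13 | (2-methylprop-1-en-1-yl)magnesium bromide | CC(C)=C[Mg]Br | starting material
14 | (2Z)-2-iodo-6-methylhepta-2,5-diene | C/C(I)=C/CC=C(C)C | intermediate
15 | formaldehyde (used as paraformaldehyde) | C=O | starting material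
16 | (4S)-4-methoxy-2-methylidenecyclohexane-1,3-dione (formed in situ) | CO[C@H]1CCC(=O)C(=C)C1=O | intermediate
17 | (1S,3aS,7S,9aR)-1-[(tert-butyldimethylsilyl)oxy]-7-methoxy-3a-methyl-2,3,3a,5,6,7,9,9a-octahydrocyclopenta[b]chromen-8(1H)-one (cis-fused; OTBS on the face opposite the pyran oxygen and C9) | CO[C@H]1CCC2=C(C1=O)C[C@@H]3[C@@H](O[Si](C)(C)C(C)(C)C)CC[C@]3(C)O2 | intermediate
18 | (1S,3aS,7S,9aR)-1-hydroxy-7-methoxy-3a-methyl-2,3,3a,5,6,7,9,9a-octahydrocyclopenta[b]chromen-8(1H)-one | CO[C@H]1CCC2=C(C1=O)C[C@@H]3[C@@H](O)CC[C@]3(C)O2 | intermediate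
19 | (3aS,7S,9aS)-7-methoxy-3a-methyl-2,3,3a,5,6,7,9,9a-octahydrocyclopenta[b]chromene-1,8-dione | CO[C@H]1CCC2=C(C1=O)C[C@@H]3C(=O)CC[C@]3(C)O2 | intermediate
20 | (3aS,7S,9aS)-7-methoxy-3a-methyl-8-oxo-3,3a,5,6,7,8,9,9a-octahydrocyclopenta[b]chromen-1-yl trifluoromethanesulfonate | CO[C@H]1CCC2=C(C1=O)C[C@@H]3C(OS(=O)(=O)C(F)(F)F)=CC[C@]3(C)O2 | intermediate
21 | [(2E)-6-methylhepta-2,5-dien-2-yl]lithium (formed in situ) | C/C([Li])=C/CC=C(C)C | intermediate
22 | [(2Z)-6-methylhepta-2,5-dien-2-yl]zinc bromide (formed in situ) | C/C([Zn]Br)=C/CC=C(C)C | intermediate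
23 | (3aS,7S,9aR)-7-methoxy-3a-methyl-1-[(2Z)-6-methylhepta-2,5-dien-2-yl]-3,3a,5,6,7,9-hexahydrocyclopenta[b]chromen-8(9aH)-one | CO[C@H]1CCC2=C(C1=O)C[C@@H]3C(/C(C)=C\CC=C(C)C)=CC[C@]3(C)O2 | intermediate
24 | (4S)-3-hydroxy-2-{[(1R,2S)-2-hydroxy-2-methyl-5-[(2Z)-6-methylhepta-2,5-dien-2-yl]cyclopent-4-en-1-yl]methyl}-4-methoxycyclohex-2-en-1-one | CO[C@H]1CCC(=O)C(C[C@@H]2C(/C(C)=C\CC=C(C)C)=CC[C@]2(C)O)=C1O | target

Total step count: 15. Longest linear sequence: 10 steps (steps 1–4 and 10–15).

Steps most likely to fail

Step 10. The hindered alkene of 8, deactivated by its allylic oxygen, may add too slowly, so that 16 is drained by Michael addition of a second molecule of 5 or by an ene pathway. The fallback sets out from 5 and returns at 17. It generates 16 in the absence of free dione: thiomethylation of 5 with formaldehyde and thiophenol should give the sulfide (4S)-3-hydroxy-4-methoxy-2-[(phenylsulfanyl)methyl]cyclohex-2-en-1-one F1. Periodate oxidation would give the sulfoxide (4S)-3-hydroxy-4-methoxy-2-[(phenylsulfinyl)methyl]cyclohex-2-en-1-one F2. Warming F2 with 8 in toluene should release 16 slowly by sulfoxide elimination, and cycloaddition should give 17.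

Step 13. Proton transfer to the C2′ enolate followed by E1cB loss of the pyran oxygen would open the ring and erase C1′/C2′, and deprotonation at the methoxy carbon would epimerise it. The fallback sets out from 19 and returns at 23, avoiding any enolate. Alkenyllithium 21 is transmetallated with CeCl3 to [(2Z)-6-methylhepta-2,5-dien-2-yl]cerium dichloride F3. This weakly basic reagent should add to the C3′ ketone of 19 from the face opposite the C2′ substituent to give the tertiary alcohol 1-hydroxy-7-methoxy-3a-methyl-1-[(2Z)-6-methylhepta-2,5-dien-2-yl]octahydrocyclopenta[b]chromen-8-one (hydroxyl cis to C9 and to the pyran oxygen) F4. Syn-dehydration of F4 with the Burgess reagent, for which only C4′ offers a syn β-hydrogen, should give 23.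

Step 15. Hydroxide may add only slowly to the hindered enol-ether carbon of a tertiary vinylogous ester, so that prolonged base epimerises the methoxy carbon, or the ring may close again on acidification. The fallback sets out from 23 and returns at 24. The pyran is opened by a soft, weakly basic nucleophile: sodium thiophenolate in DMF should add to the enol-ether carbon and expel the tertiary alkoxide to give the vinylogous thioester (6S)-2-{[(1R,2S)-2-hydroxy-2-methyl-5-[(2Z)-6-methylhepta-2,5-dien-2-yl]cyclopent-4-en-1-yl]methyl}-6-methoxy-3-(phenylsulfanyl)cyclohex-2-en-1-one F5. This less hindered enone, carrying a better leaving group, is then hydrolysed with dilute aqueous LiOH at 0 °C to 24.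

Further compounds
F1 | step 10 | (4S)-3-hydroxy-4-methoxy-2-[(phenylsulfanyl)methyl]cyclohex-2-en-1-one | CO[C@H]1CCC(=O)C(CSc2ccccc2)=C1O
F2 | step 10 | (4S)-3-hydroxy-4-methoxy-2-[(phenylsulfinyl)methyl]cyclohex-2-en-1-one (either configuration at sulfur) | CO[C@H]1CCC(=O)C(CS(=O)c2ccccc2)=C1O
F3 | step 13 | [(2Z)-6-methylhepta-2,5-dien-2-yl]cerium dichloride | C/C([Ce](Cl)Cl)=C/CC=C(C)C
F4 | step 13 | 1-hydroxy-7-methoxy-3a-methyl-1-[(2Z)-6-methylhepta-2,5-dien-2-yl]octahydrocyclopenta[b]chromen-8-one (hydroxyl cis to C9 and the pyran oxygen) | CO[C@H]1CCC2=C(C1=O)C[C@@H]3[C@@](O)(/C(C)=C\CC=C(C)C)CC[C@]3(C)O2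
F5 | step 15 | (6S)-2-{[(1R,2S)-2-hydroxy-2-methyl-5-[(2Z)-6-methylhepta-2,5-dien-2-yl]cyclopent-4-en-1-yl]methyl}-6-methoxy-3-(phenylsulfanyl)cyclohex-2-en-1-one | CO[C@H]1CCC(Sc2ccccc2)=C(C[C@@H]2C(/C(C)=C\CC=C(C)C)=CC[C@]2(C)O)C1=O
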